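**Plan**

1. Retrosynthetic cuts: the aryl ether bond C11–O (scopoletin put on last), then ring A at C3–C4, then ring B at C9–C10 and C5–C6 (Diels–Alder).
2. Enabling feature: in ring A the fully substituted C4 (gem-dimethyl) sits next to the oxygenated C3, so C3–C4 can be read as a tertiary C4 radical adding to a C3 nitrile.
3. Forward order: ring B is built first by a catalysed endo Diels–Alder reaction of a 1,2-disubstituted diene with an α-methyl dienal; the C10 formyl group is extended to a 2-cyanoethyl chain.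
4. Ring A is closed last: hydrogen-atom transfer to the C5 isopropenyl group gives the C4 radical, which cyclises 6-exo-dig onto the nitrile to give the 4,4-dimethyl-3-ketone.
5. Stereochemistry: C9, C10 and C5 come from the Diels–Alder step (endo rule, E-dienophile, chiral catalyst), which presets the trans ring fusion; the axial C3 alcohol comes from equatorial hydride delivery.

Key step: step 7

Remark on numbering: drimane numbering is used (ring A = C1–C5 and C10; ring B = C5–C10; C11 = the CH2O carbon on C9).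
Assumption: the sense of induction in step 4 is assigned from the formyl C–H···O pre-transition-state model for α-substituted enals on protonated oxazaborolidines; on that basis the (R)-catalyst is specified, and its mirror image would be used without other change if the adduct proved antipodal.

**Step 1**
Reactants: 1 methacrolein; 2 2-(triphenyl-λ5-phosphanylidene)propanal
Product: 3 (E)-2,4-dimethylpenta-2,4-dienal
Conditions: 1 (3 equiv), toluene, 70 °C, sealed vessel
Reagents that add atoms: none
Why: Wittig olefination with a formyl-stabilised ylide is E-selective, and the unhindered enal 1, used in excess, should react faster than the more hindered dienal product.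

**Step 2**
Reactants: 4 (E)-3-methylpent-2-en-4-yn-1-ol
Product: 5 (E)-3-methylpenta-2,4-dien-1-ol
Conditions: H2 (1 atm), Pd/CaCO3 poisoned with Pb(OAc)2, quinoline, EtOAc, 20 °C
Reagents that add atoms: none
Why: Lindlar-type semi-hydrogenation should stop the terminal alkyne at the vinyl stage and leave the trisubstituted E-alkene untouched.

**Step 3**
Reactants: 5 (E)-3-methylpenta-2,4-dien-1-ol
Product: 6 tert-butyl{[(2E)-3-methylpenta-2,4-dien-1-yl]oxy}diphenylsilane
Conditions: TBDPSCl, imidazole, DMF, 20 °C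
Reagents that add atoms: tert-butyl(chloro)diphenylsilane, CC(C)(C)[Si](Cl)(c1ccccc1)c1ccccc1
Why: Standard silylation of a primary allylic alcohol; the bulky, acid-resistant silyl ether is chosen to survive the acid catalyst of step 4 and the aqueous acid of step 7.

**Step 4**
Reactants: 6 tert-butyl{[(2E)-3-methylpenta-2,4-dien-1-yl]oxy}diphenylsilane; 3 (E)-2,4-dimethylpenta-2,4-dienal
Product: 7 (1R,2S,6R)-2-({[tert-butyl(diphenyl)silyl]oxy}methyl)-1,3-dimethyl-6-(prop-1-en-2-yl)cyclohex-3-ene-1-carbaldehyde (formyl cis to the silyloxymethyl group, trans to the isopropenyl group)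
Conditions: (R)-1-(2-methylphenyl)-3,3-diphenyltetrahydro-1H,3H-pyrrolo[1,2-c][1,3,2]oxazaborole (20 mol %), (CF3SO2)2NH (18 mol %), 6 (1.5 equiv), CH2Cl2, −78 → −40 °C
Reagents that add atoms: none
Why: Catalysed normal-demand Diels–Alder reaction in which the boron-bound formyl group activates the α,β-alkene of 3, the 1-(silyloxymethyl) group of the diene steers its free terminus C6 to the β-carbon C5 so that C9 bonds to the formyl-bearing C10, the endo formyl orientation puts C11 cis to the formyl carbon, the E geometry of 3 keeps formyl and isopropenyl trans, and the catalyst shields one enal face to fix the absolute configuration.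

**Step 5**
Reactants: 7 (1R,2S,6R)-2-({[tert-butyl(diphenyl)silyl]oxy}methyl)-1,3-dimethyl-6-(prop-1-en-2-yl)cyclohex-3-ene-1-carbaldehyde
Product: 8 (2E)-3-[(1R,2S,6R)-2-({[tert-butyl(diphenyl)silyl]oxy}methyl)-1,3-dimethyl-6-(prop-1-en-2-yl)cyclohex-3-en-1-yl]prop-2-enenitrile
Conditions: (EtO)2P(O)CH2CN, NaH, THF, 0 → 20 °C
Reagents that add atoms: diethyl cyanomethylphosphonate, CCOP(=O)(CC#N)OCC
Why: Horner–Wadsworth–Emmons olefination with the small cyanomethylphosphonate anion should tolerate the neopentyl-type aldehyde, which has no α-hydrogen to epimerise; the alkene geometry is irrelevant because this double bond is reduced next.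

**Step 6**
Reactants: 8 (2E)-3-[(1R,2S,6R)-2-({[tert-butyl(diphenyl)silyl]oxy}methyl)-1,3-dimethyl-6-(prop-1-en-2-yl)cyclohex-3-en-1-yl]prop-2-enenitrile
Product: 9 3-[(1R,2S,6R)-2-({[tert-butyl(diphenyl)silyl]oxy}methyl)-1,3-dimethyl-6-(prop-1-en-2-yl)cyclohex-3-en-1-yl]propanenitrile
Conditions: Mg turnings, MeOH, 0 → 20 °C
Reagents that add atoms: none
Why: Single-electron conjugate reduction by Mg in MeOH is specific for the alkene conjugated to the nitrile and should leave the isolated isopropenyl and ring alkenes, the nitrile and the silyl ether untouched.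

**Step 7**
Reactants: 9 3-[(1R,2S,6R)-2-({[tert-butyl(diphenyl)silyl]oxy}methyl)-1,3-dimethyl-6-(prop-1-en-2-yl)cyclohex-3-en-1-yl]propanenitrile
Product: 11 (4aR,5S,8aS)-5-({[tert-butyl(diphenyl)silyl]oxy}methyl)-1,1,4a,6-tetramethyl-3,4,4a,5,8,8a-hexahydronaphthalen-2(1H)-one, via NH ketimine 10 (not isolated)
Conditions: Fe(acac)3 (30 mol %), PhSiH3 (3 equiv), EtOH/ethylene glycol, 60 °C; then 1 M aq. HCl, THF, 20 °C
Reagents that add atoms: water, O
Why: An iron hydride formed from Fe(acac)3 and PhSiH3 in EtOH transfers a hydrogen atom to the terminal CH2 of the isopropenyl group, giving the tertiary C4 radical, which adds to the nitrile carbon C3 to form the C3–C4 bond; the iminyl radical is reduced to ketimine 10 and hydrolysed to the ketone. The closest known reaction type is the hydrogen-atom-transfer-initiated cyclisation of alkenyl nitriles to cyclic ketones, a variant of the classical radical cyclisation onto nitriles. Ring A closes in the 6-exo-dig mode through a chair-like transition state in which the C5 and C10 tethers are both equatorial. No new stereocentre is formed (C4 becomes the gem-dimethyl quaternary carbon), and the trans ring fusion follows from the C5 and C10 configurations set in step 4. The step needs hydrogen-atom transfer to the 1,1-disubstituted alkene in preference to the trisubstituted ring alkene, which the exposed terminal CH2 should secure as in limonene-type substrates. It also needs cyclisation to outrun reduction of the radical, which is favoured by the gauche, pre-organised arrangement of the two tethers and the absence of a fast hydrogen donor.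

**Step 8**
Reactants: 11 (4aR,5S,8aS)-5-({[tert-butyl(diphenyl)silyl]oxy}methyl)-1,1,4a,6-tetramethyl-3,4,4a,5,8,8a-hexahydronaphthalen-2(1H)-one
Product: 12 (2S,4aR,5S,8aS)-5-({[tert-butyl(diphenyl)silyl]oxy}methyl)-1,1,4a,6-tetramethyl-1,2,3,4,4a,5,8,8a-octahydronaphthalen-2-ol
Conditions: LiBH(s-Bu)3 (L-Selectride), THF, −78 → 0 °C; then H2O
Reagents that add atoms: none
Why: Ketone reduction with a bulky trialkylborohydride, which avoids the axial trajectory (1,3-diaxial hydrogens at C1 and C5) and attacks equatorially, should give the axial (3S) alcohol anti to the C10 methyl group, as is usual for 4,4-dimethyl-3-oxo terpenoids.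

**Step 9**
Reactants: 12 (2S,4aR,5S,8aS)-5-({[tert-butyl(diphenyl)silyl]oxy}methyl)-1,1,4a,6-tetramethyl-1,2,3,4,4a,5,8,8a-octahydronaphthalen-2-ol
Product: 13 (2S,4aR,5S,8aS)-5-(hydroxymethyl)-1,1,4a,6-tetramethyl-1,2,3,4,4a,5,8,8a-octahydronaphthalen-2-ol
Conditions: Bu4NF, THF, 20 °C
Reagents that add atoms: none
Why: Fluoride-driven cleavage of the Si–O bond; nothing else in 12 is sensitive to fluoride or mild base.

**Step 10**
Reactants: 13 (2S,4aR,5S,8aS)-5-(hydroxymethyl)-1,1,4a,6-tetramethyl-1,2,3,4,4a,5,8,8a-octahydronaphthalen-2-ol; 14 scopoletin (7-hydroxy-6-methoxy-2H-chromen-2-one)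
Product: 15 7-{[(1S,4aS,6S,8aR)-6-hydroxy-2,5,5,8a-tetramethyl-1,4,4a,5,6,7,8,8a-octahydronaphthalen-1-yl]methoxy}-6-methoxy-2H-chromen-2-one (CNP0218138.1)
Conditions: PPh3, DIAD, THF, 0 → 20 °C
Reagents that add atoms: none
Why: Mitsunobu etherification in which the acidic phenol 14 is alkylated by the oxyphosphonium salt of the primary C11 alcohol, while the axial, neopentyl-type C3 alcohol is too hindered to be activated; no stereocentre is touched.

**Compound list**

1 | methacrolein (2-methylprop-2-enal) | C=C(C)C=O | starting material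
2 | 2-(triphenyl-λ5-phosphanylidene)propanal | CC(C=O)=P(c1ccccc1)(c1ccccc1)c1ccccc1 | starting material
3 | (E)-2,4-dimethylpenta-2,4-dienal | C=C(C)/C=C(\C)C=O | intermediate
4 | (E)-3-methylpent-2-en-4-yn-1-ol | C#C/C(C)=C/CO | starting material
5 | (E)-3-methylpenta-2,4-dien-1-ol | C=C/C(C)=C/CO | intermediate
6 | tert-butyl{[(2E)-3-methylpenta-2,4-dien-1-yl]oxy}diphenylsilane | C=C/C(C)=C/CO[Si](c1ccccc1)(c1ccccc1)C(C)(C)C | intermediate
7 | (1R,2S,6R)-2-({[tert-butyl(diphenyl)silyl]oxy}methyl)-1,3-dimethyl-6-(prop-1-en-2-yl)cyclohex-3-ene-1-carbaldehyde | CC(C)(C)[Si](c1ccccc1)(c1ccccc1)OC[C@H]1C(C)=CC[C@H](C(C)=C)[C@]1(C=O)C | intermediate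
8 | (2E)-3-[(1R,2S,6R)-2-({[tert-butyl(diphenyl)silyl]oxy}methyl)-1,3-dimethyl-6-(prop-1-en-2-yl)cyclohex-3-en-1-yl]prop-2-enenitrile | CC(C)(C)[Si](c1ccccc1)(c1ccccc1)OC[C@H]1C(C)=CC[C@H](C(C)=C)[C@]1(/C=C/C#N)C | intermediate
9 | 3-[(1R,2S,6R)-2-({[tert-butyl(diphenyl)silyl]oxy}methyl)-1,3-dimethyl-6-(prop-1-en-2-yl)cyclohex-3-en-1-yl]propanenitrile | CC(C)(C)[Si](c1ccccc1)(c1ccccc1)OC[C@H]1C(C)=CC[C@H](C(C)=C)[C@]1(CCC#N)C | intermediate
10 | (4aR,5S,8aS)-5-({[tert-butyl(diphenyl)silyl]oxy}methyl)-1,1,4a,6-tetramethyl-3,4,4a,5,8,8a-hexahydronaphthalen-2(1H)-imine (NH ketimine) | CC(C)(C)[Si](c1ccccc1)(c1ccccc1)OC[C@H]1C(C)=CC[C@@H]2C(C)(C)C(=N)CC[C@]21C | intermediate (not isolated)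
11 | (4aR,5S,8aS)-5-({[tert-butyl(diphenyl)silyl]oxy}methyl)-1,1,4a,6-tetramethyl-3,4,4a,5,8,8a-hexahydronaphthalen-2(1H)-one | CC(C)(C)[Si](c1ccccc1)(c1ccccc1)OC[C@H]1C(C)=CC[C@@H]2C(C)(C)C(=O)CC[C@]21C | intermediate
12 | (2S,4aR,5S,8aS)-5-({[tert-butyl(diphenyl)silyl]oxy}methyl)-1,1,4a,6-tetramethyl-1,2,3,4,4a,5,8,8a-octahydronaphthalen-2-ol | CC(C)(C)[Si](c1ccccc1)(c1ccccc1)OC[C@H]1C(C)=CC[C@@H]2C(C)(C)[C@@H](O)CC[C@]21C | intermediate
13 | (2S,4aR,5S,8aS)-5-(hydroxymethyl)-1,1,4a,6-tetramethyl-1,2,3,4,4a,5,8,8a-octahydronaphthalen-2-ol | OC[C@H]1C(C)=CC[C@@H]2C(C)(C)[C@@H](O)CC[C@]21C | intermediate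
14 | scopoletin (7-hydroxy-6-methoxy-2H-chromen-2-one) | COc1cc2ccc(=O)oc2cc1O | starting material
15 | 7-{[(1S,4aS,6S,8aR)-6-hydroxy-2,5,5,8a-tetramethyl-1,4,4a,5,6,7,8,8a-octahydronaphthalen-1-yl]methoxy}-6-methoxy-2H-chromen-2-one | COc1cc2ccc(=O)oc2cc1OC[C@H]1C(C)=CC[C@@H]2C(C)(C)[C@@H](O)CC[C@]21C | target

**Totals**

Total step count: 10. Longest linear sequence: 9 steps (4 → 15, steps 2–10); the dienophile branch (step 1) joins at step 4.

**Steps most likely to fail**

Step 4 (Diels–Alder). The diene may add to the terminal isopropenyl alkene of dienal 3 instead of the α,β-alkene, or add in the reversed orientation, so that too little of the required adduct forms. The fallback sets out from silyl ether 6 and ylide 2. Wittig reaction of 2 with methylglyoxal should give (E)-2-methyl-4-oxopent-2-enal F1, a dienophile with a single, doubly activated alkene. Its catalysed Diels–Alder addition to 6 under the conditions of step 4 should give (1S,2S,6S)-6-acetyl-2-({[tert-butyl(diphenyl)silyl]oxy}methyl)-1,3-dimethylcyclohex-3-ene-1-carbaldehyde F2 (formyl endo, orientation steered by the catalyst-bound formyl group). Aldehyde-selective Horner–Wadsworth–Emmons reaction with diethyl cyanomethylphosphonate gives the unsaturated keto nitrile F3, and Mg/MeOH reduction gives the saturated keto nitrile F4. Wittig methylenation of the methyl ketone (Ph3P=CH2, THF) then returns the route at nitrile 9.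

Step 7 (radical ring closure). Reduction or disproportionation of the tertiary C4 radical may outpace its slow 6-exo addition to the nitrile, or hydrogen-atom transfer may also occur at the ring alkene. The fallback sets out from nitrile 9. DIBAL-H reduction (toluene, −78 °C, aqueous work-up) gives 3-[(1R,2S,6R)-2-({[tert-butyl(diphenyl)silyl]oxy}methyl)-1,3-dimethyl-6-(prop-1-en-2-yl)cyclohex-3-en-1-yl]propanal F5. The same hydrogen-atom-transfer radical generation (Fe(acac)3, PhSiH3, EtOH) then meets a much faster carbonyl acceptor and should close ring A to the C3 alcohols F6 as a mixture of epimers. Oxidation with Dess–Martin periodinane returns the route at ketone 11.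

Step 10 (etherification). Activation and displacement at the β-branched, axial C11 carbinol may be slow, leaving the betaine to be consumed unproductively. The fallback sets out from diol 13. Selective sulfonylation of the primary hydroxyl (MsCl, Et3N, CH2Cl2, −20 °C) gives [(1S,4aS,6S,8aR)-6-hydroxy-2,5,5,8a-tetramethyl-1,4,4a,5,6,7,8,8a-octahydronaphthalen-1-yl]methyl methanesulfonate F7. Displacement by the cesium salt of scopoletin 14 (Cs2CO3, DMF, 70 °C) then gives target 15.

**Further compounds**

F1 | step 4 | (E)-2-methyl-4-oxopent-2-enal | O=C/C(C)=C/C(C)=O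
F2 | step 4 | (1S,2S,6S)-6-acetyl-2-({[tert-butyl(diphenyl)silyl]oxy}methyl)-1,3-dimethylcyclohex-3-ene-1-carbaldehyde | CC(C)(C)[Si](c1ccccc1)(c1ccccc1)OC[C@H]1C(C)=CC[C@H](C(C)=O)[C@]1(C=O)C
F3 | step 4 | (2E)-3-[(1S,2S,6S)-6-acetyl-2-({[tert-butyl(diphenyl)silyl]oxy}methyl)-1,3-dimethylcyclohex-3-en-1-yl]prop-2-enenitrile | CC(C)(C)[Si](c1ccccc1)(c1ccccc1)OC[C@H]1C(C)=CC[C@H](C(C)=O)[C@]1(/C=C/C#N)C
F4 | step 4 | 3-[(1S,2S,6S)-6-acetyl-2-({[tert-butyl(diphenyl)silyl]oxy}methyl)-1,3-dimethylcyclohex-3-en-1-yl]propanenitrile | CC(C)(C)[Si](c1ccccc1)(c1ccccc1)OC[C@H]1C(C)=CC[C@H](C(C)=O)[C@]1(CCC#N)C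
F5 | step 7 | 3-[(1R,2S,6R)-2-({[tert-butyl(diphenyl)silyl]oxy}methyl)-1,3-dimethyl-6-(prop-1-en-2-yl)cyclohex-3-en-1-yl]propanal | CC(C)(C)[Si](c1ccccc1)(c1ccccc1)OC[C@H]1C(C)=CC[C@H](C(C)=C)[C@]1(CCC=O)C
F6 | step 7 | (4aR,5S,8aS)-5-({[tert-butyl(diphenyl)silyl]oxy}methyl)-1,1,4a,6-tetramethyl-1,2,3,4,4a,5,8,8a-octahydronaphthalen-2-ol, mixture of C2 epimers | CC(C)(C)[Si](c1ccccc1)(c1ccccc1)OC[C@H]1C(C)=CC[C@@H]2C(C)(C)C(O)CC[C@]21C
F7 | step 10 | [(1S,4aS,6S,8aR)-6-hydroxy-2,5,5,8a-tetramethyl-1,4,4a,5,6,7,8,8a-octahydronaphthalen-1-yl]methyl methanesulfonate | CS(=O)(=O)OC[C@H]1C(C)=CC[C@@H]2C(C)(C)[C@@H](O)CC[C@]21C
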